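Amounts first: what counts in the end is how the Z charged divides between E and X, so we follow fractions of that charge and write z for the fraction of Z left.

| flask | Z | G | L | remark | time | volume of the second phase over the first |
|---|---|---|---|---|---|---|
| beta | 0.050 M | 0.075 M | 0.010 M | run made earlier |  |  |
| zeta | 0.050 M | 0.075 M | 0.022 M | run made earlier |  |  |
| theta | 0.075 M | 0.075 M | 0.015 M | run made earlier |  |  |
| flask | 0.050 M | 0.0750 M | 0.0150 M |  | 15 h | 0.25 |

- beta (time / h: E / %): 2.50: 22; 5.00: 29; 8.00: 30; 10.0: 32; 12.0: 34
- zeta (time / h: E / %): 1.00: 3; 2.00: 10; 3.00: 19; 6.00: 26; 12.0: 27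
- theta (time / h: E / %): 1.00: 6; 3.00: 17; 6.00: 22; 8.00: 21; 12.0: 22

(scatter of a reading: 1.5 percentage points)

- percent here means Z units held: one X or D counts as two
- in the second phase: G; everything else is in the first
- charges count per volume of the first phase; a concentration in a rate is the amount of a species over the volume of its own phase; every rate counts per litre of the first phase
- the analysis behind the earlier runs scatters by 1.5 percentage points, standard deviation
- what may be going on: Q <-> G; Z + Q -> E; 2 Z -> X; Q + L -> J; Z + E -> D
- the earlier runs hold the two phases in the same ratio of volumes as the flask asked about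

- amount of E at 15 h, in percent of the Z charged
- the change that raises the amount of E at 15 h, in percent of the Z charged most ("none" if none brings more than 2 percentage points) (Friday's / Tuesday's / none)
- amount of E at 15 h, in percent of the Z charged, after Tuesday's

- Friday's: doubling the transfer coefficient of G, all else as stated
- Tuesday's: doubling the amount of G, all else as stated

Our own reckoning draws the curve of E in the flask.

1. Start: we take the slope of E in the flask as near zero at first. We take L to seize Q first, while Z pairs to X. Carried back, zeta's straight rise meets zero at 0.889 h. Scaled by L, the flask's lag (induction period) is 0.606 h.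

2. Rise: zeta then climbs 0.0900 h⁻¹ of the charge, and we give the flask that slope.

3. Level: dividing the rate of Z to E by the rate of Z lost to X removes time. E takes the share ρ/(ρ+z), where ρ is the z at which both routes use Z equally; ρ/z is the selectivity factor. We neglect D, hold Q steady after the lag and take this share at the middle of the span. The ratio w of Z lost to Z in E then equals a lag term, growing with L, plus 0.5/ρ, and both scale with the Z charged. Beta's last readings average 32.0%, which gives w = 2.12, and zeta's last readings average 26.5%, which gives 2.77. A straight line back to no L gives 1.58, so the tie level is 31.6% of the charge.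

4. Flask: its L gives w = 2.40, so the level is 29.5%. Drawn straight, the rise crosses that level near 3.88 h. Theta, unused so far, comes out at 21.8%, and its last readings average 21.7%.

5. Changes: we let Friday's multiply the lag term by 0.5, giving 33.4%. Tuesday's does that and doubles ρ, giving 45.5%, which is higher.

The forecast gave 30% (27.5% to 33%), chose Tuesday's, and put that change at 44% (38% to 50%), below our figure. Its ground for the choice was “Doubling the transfer coefficient cannot beat this”.

The flask gives 29.6%. Tuesday's gains 12 percentage points and Friday's 6.3 points, so the choice is Tuesday's, reaching 42.0%.

    Q ⇌ G, rate k1*([Q] - [G]/K1) per volume of the first phase (partition coefficient = 3.40, kL = 1.30 × 10⁻⁴ s⁻¹)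
    Z + Q → E (k = 0.00600 L mol⁻¹ s⁻¹)
    2 Z → X (k = 0.00380 L mol⁻¹ s⁻¹)
    Q + L → J (k = 0.220 L mol⁻¹ s⁻¹)
    Z + E → D (k = 3.10 × 10⁻⁴ L mol⁻¹ s⁻¹)

The neighbouring flask is the same flask read at 4.0 h, with 5.2% of its Z still there. At the tie level of 31.6%, the middle of that remainder gives E a share of 92.4%, so the remainder should still bring 4.8 points. Taken from the final 29.6%, that puts E at 24.8% in the neighbouring flask, and the simulation reads 25.1%.

Readings and results were generated by integration with constants of no real substance.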